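The numbers in the tables come from a simulation for substances that don't exist; scatter was added.

Early in a run the bench rule works: more coupling partner per substrate gives more target. At 1.50 h the grey run, with 1.3 M of coupling partner, holds 79.2% of target, more than the 67.2% of the blue run with 0.75 M.

| flask | substrate | coupling partner | remark | time |
|---|---|---|---|---|
| ochre | 0.41 M | 0.75 M | run made earlier |  |
| violet | 0.68 M | 0.75 M | run made earlier |  |
| blue | 0.57 M | 0.75 M | run made earlier |  |
| grey | 0.50 M | 1.3 M | run made earlier |  |
| south-east | 0.50 M | 0.750 M |  | 40 h |
| south-west | 0.80 M | 3.00 M |  | 60 h |

| ochre: time / h | ochre: target / % | violet: time / h | violet: target / % | blue: time / h | blue: target / % | grey: time / h | grey: target / % |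
|---|---|---|---|---|---|---|---|
| 2.00 | 73.8 | 4.00 | 76.4 | 1.50 | 67.2 | 1.50 | 79.2 |
| 5.00 | 79.1 | 8.00 | 72.7 | 3.00 | 77.2 | 3.00 | 82.6 |
| 10.0 | 70.0 | 12.0 | 65.8 | 6.00 | 77.5 | 6.00 | 77.9 |
| 15.0 | 63.9 | 15.0 | 65.4 | 10.0 | 70.6 | 10.0 | 68.4 |
| 20.0 | 59.8 | 20.0 | 61.7 | 20.0 | 60.2 | 20.0 | 59.7 |

(standard deviation of a reading: 1 percentage point)

* the flask that ends with the higher amount of target, in percent of the substrate charged, or "neither" when 2 percentage points or less lies between them (south-east / south-west / neither)
* final target, as a percentage of the substrate charged, in south-east
* final target, as a percentage of the substrate charged, in south-west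

- percentages count the substrate that a species holds: one idle adduct counts as two
- target is meant together with its idle adduct
- steps under discussion: substrate + target <-> idle adduct; substrate + coupling partner -> target; 2 coupling partner -> homo dimer; target <-> isomer of the product
- in an amount of target, one idle adduct counts as one target

Applied honestly, the rule picks south-west, with 3.75 coupling partner per substrate against 1.50 in south-east. But it is a rule of kinetic control, and it stops working: at 20.0 h grey reads 59.7% and blue 60.2%, a difference less than the scatter of one reading. Past the peak we take the fall to be target sliding to its isomer, towards thermodynamic control, and we count that fall in powers of ten. The decade time is the time in which the gap between target and its plateau shrinks tenfold. It is the step between readings times the logarithm of ten, divided by the logarithm of the ratio of successive falls. The last readings of ochre give: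

falls: 6.1 percentage points, then 4.1 points, each over 5.00 h

decade time: 29.0 h

gap above the plateau at 20.0 h: 8.4 points

The border of the bench rule is the ratio of time to decade time. Grey's highest reading, at 3.00 h, lies at 0.103 decades, while the asked times lie at 1.38 in south-east and 2.07 in south-west. Taking ochre's gap at 20.0 h for both flasks, our reckoning leaves:

south-east: 1.7 points

south-west: 0.35 points

So south-east stands 1.4 points higher, less than the margin of 2 points.

The forecast also says neither, with south-east at 53% (49% to 57%) and south-west at 54% (48% to 59%). Its ground reads: “That fall is the reversible slide to the isomer.” It differs from us in direction, putting south-west higher by 1 point.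

South-east ends at 56.7% and south-west at 56.5%, so the answer is neither.

    substrate + target ⇌ idle adduct, settled at all times (K = 1.90 M⁻¹)
    substrate + coupling partner → target, rate k2*[substrate]*[coupling partner]^0.5 (k = 1.50 M⁻⁰·⁵ h⁻¹)
    2 coupling partner → homo dimer (k = 0.00370 M⁻¹ h⁻¹)
    target ⇌ isomer of the product (K = 0.770, k = 0.0620 h⁻¹)

South-east still lies 0.2 points above its value at 400 h. Counted with our decade time, itself read off scattered readings, its gap of 3.4 points at 20.0 h comes to an estimated 0.69 points, more than the flask keeps, yet less than the margin. South-west read at 15 h holds 62.4%, and the 1.55 decades up to 60 h count its gap down to an estimated 0.17 points, again less than the margin. South-west itself stands at 56.5%, against 56.5% at 600 h.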